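**Strategy.** The C2-symmetric hydrocarbon is cut at C11–C11′ into two identical drim-8-en-11-yl halves (drimane numbering), and ring B of each half into the C6–C5–C10 edge of ring A plus a C7–C8–C9 unit. In one operation under [Cu((R,R)-tBu-box)(H2O)2](SbF6)2 (divalent copper), an exocyclic methylene cyclohexane and an isopropenyl α-keto ester are joined by two consecutive ene reactions, C6–C7 and then C9–C10. This closes ring B and sets C10. The step exploits the quaternary C4 beside C5: only C10–H, then only C6–H, can be transferred. The leftover C5=C6 alkene and C9 carbinol become 5α-H and the C8=C9 alkene, and homocoupling of the allylic bromide joins the halves.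

Key step: step 3

Remark on the chemistry: atoms carry drimane numbers (ring A = C1–C5 and C10; ring B = C5–C10; C11 on C9; C12 on C8); tBu-box is 2,2′-(propane-2,2-diyl)bis[(4R)-4-tert-butyl-4,5-dihydro-1,3-oxazole]. The sense of induction of the copper complex is assumed to follow that of intermolecular pyruvate ester ene reactions. Ketone 1 is used as the racemate because its stereocentre is erased in step 3.

Step 1
Reactants: 1 2,2,6-trimethylcyclohexanone (racemic)
Product: 2 1,1,3-trimethyl-2-methylenecyclohexane (racemic)
Conditions: Ph3PCH3Br, KOtBu, toluene, 110 °C
Reagents that add atoms: methyltriphenylphosphonium bromide, C[P+](c1ccccc1)(c1ccccc1)c1ccccc1.[Br-]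
Why: Wittig methylenation with the ylide made by KOtBu in hot toluene is the usual answer to a hindered, enolisable ketone and should give the exocyclic alkene without touching the ring.

Step 2
Reactants: 3 diethyl oxalate; 4 isopropenylmagnesium bromide
Product: 5 ethyl 3-methyl-2-oxobut-3-enoate
Conditions: 4 added to excess 3, THF, −78 °C; then 1 M HCl; used at once
Reagents that add atoms: none
Why: Monoacylation of a Grignard reagent by a dialkyl oxalate at low temperature should stop at the α-keto ester because the tetrahedral magnesium chelate survives until the quench; the product is used fresh because it tends to dimerise.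

Step 3
Reactants: 2 1,1,3-trimethyl-2-methylenecyclohexane; 5 ethyl 3-methyl-2-oxobut-3-enoate
Product: 7 ethyl (8R,9R,10S)-9-hydroxydrim-5-en-11-oate, via monocyclic keto ester 6 (not isolated)
Conditions: [Cu((R,R)-tBu-box)(H2O)2](SbF6)2 (divalent copper, 10 mol %), CH2Cl2, 0 °C to 25 °C
Reagents that add atoms: none
Why: Proposed new method: the chelated α-keto ester 5 should act first as a vinylogous enophile, so that C6 of 2 adds to C7 and C10–H passes to C8 (ene reaction, giving 6 with the C5=C10 alkene), and the same copper chelate should then activate the C9 ketone for attack by C10 with loss of C6–H (stepwise carbonyl-ene, Prins-type closure); the closest known reaction types are the Me2AlCl-induced sequential ene annulation of alkylidenecycloalkanes with enones and the enantioselective carbonyl-ene reaction of α-keto esters under copper bis(oxazoline) complexes, shown inter- and intramolecularly but not as one sequence. Ring B should close in the 6-endo mode at C10 through a chair-like transition state, because the 5-exo alternative at C5 would place a second quaternary carbon beside C4. C9 is set by the ligand, which by analogy with pyruvate ene reactions should leave the Re face of the chelated ketone open; C10 follows from C9 through the chair with the ester equatorial and the C9–O bond axial, anti to the C10 methyl group. C8 equilibrates through the enol of 6 and should take the equatorial methyl; C8 and C9 are erased in step 5. The step needs 1,4- over 1,2-addition in the first ene event, which the unsubstituted C7 terminus should secure, and single hydrogen-transfer sites, which the quaternary C4 secures by leaving only C10–H and then only C6–H.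

Step 4
Reactants: 7 ethyl (8R,9R,10S)-9-hydroxydrim-5-en-11-oate
Product: 8 ethyl (5S,8R,9R,10S)-9-hydroxydriman-11-oate
Conditions: [Ir(cod)(PCy3)(py)]PF6 (monovalent iridium, 5 mol %), H2 (1 atm), CH2Cl2, 25 °C
Reagents that add atoms: none
Why: Hydroxyl-directed homogeneous hydrogenation: the homoallylic 9α-OH should hold the iridium on the α-face, which is also the open face because the C10 methyl and the 4β-methyl screen the β-face, so that C5 receives its hydrogen from below (5S, trans-decalin).

Step 5
Reactants: 8 ethyl (5S,8R,9R,10S)-9-hydroxydriman-11-oate
Product: 9 ethyl (5S,10S)-drim-8-en-11-oate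
Conditions: SOCl2, pyridine, CH2Cl2, 0 °C to 25 °C
Reagents that add atoms: none
Why: Dehydration of a tertiary α-hydroxy ester through its chlorosulfite by anti elimination of the axial 8β-H and the axial 9α-oxygen; C8 carries the only β-hydrogen (C10 is quaternary), so only the conjugated C8=C9 alkene can form.

Step 6
Reactants: 9 ethyl (5S,10S)-drim-8-en-11-oate
Product: 10 (5S,10S)-drim-8-en-11-ol
Conditions: LiAlH4, Et2O, 0 °C to 25 °C
Reagents that add atoms: none
Why: 1,2-Reduction of the hindered, fully substituted enoate by LiAlH4 should give the allylic alcohol without touching the tetrasubstituted alkene.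

Step 7
Reactants: 10 (5S,10S)-drim-8-en-11-ol
Product: 11 (5S,10S)-11-bromodrim-8-ene
Conditions: CBr4, PPh3, CH2Cl2, 0 °C; used crude
Reagents that add atoms: carbon tetrabromide, BrC(Br)(Br)Br
Why: Appel bromination by SN2 at the primary allylic carbon under neutral conditions; transposition to C8 is disfavoured because that carbon is fully substituted.

Step 8
Reactants: 11 (5S,10S)-11-bromodrim-8-ene (two molecules)
Product: 12 1,2-bis[(4aS,8aS)-2,5,5,8a-tetramethyl-3,4,4a,5,6,7,8,8a-octahydronaphthalen-1-yl]ethane (CNP0372467.1)
Conditions: Cp2TiCl2 (tetravalent titanium, 0.2 equiv), Mn dust (zerovalent manganese, 8 equiv), THF, 25 °C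
Reagents that add atoms: none
Why: Wurtz-type reductive homocoupling of an allylic bromide by Cp2TiCl (trivalent titanium) made in the flask should join the two allyl units at C11 (head to head) because the other allyl terminus, C8, is fully substituted; no stereocentre is touched, and any minor enantiomer of 11 should end up mostly in a separable meso diastereomer.

**Compound list**

1 | 2,2,6-trimethylcyclohexanone (racemic) | CC1CCCC(C)(C)C1=O | starting material
2 | 1,1,3-trimethyl-2-methylenecyclohexane (racemic) | C=C1C(C)CCCC1(C)C | intermediate
3 | diethyl oxalate | CCOC(=O)C(=O)OCC | starting material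
4 | isopropenylmagnesium bromide | CC(=C)[Mg]Br | starting material
5 | ethyl 3-methyl-2-oxobut-3-enoate | CCOC(=O)C(=O)C(C)=C | intermediate
6 | ethyl 3-methyl-2-oxo-5-(2,6,6-trimethylcyclohex-1-en-1-yl)pentanoate (monocyclic keto ester; C8 epimers) | CCOC(=O)C(=O)C(C)CCC1=C(C)CCCC1(C)C | intermediate
7 | ethyl (1R,2R,8aS)-1-hydroxy-2,5,5,8a-tetramethyl-1,2,3,5,6,7,8,8a-octahydronaphthalene-1-carboxylate [ethyl (8R,9R,10S)-9-hydroxydrim-5-en-11-oate] | CCOC(=O)[C@@]1(O)[C@H](C)CC=C2C(C)(C)CCC[C@]12C | intermediate
8 | ethyl (1R,2R,4aS,8aS)-1-hydroxy-2,5,5,8a-tetramethyldecahydronaphthalene-1-carboxylate [ethyl (5S,8R,9R,10S)-9-hydroxydriman-11-oate] | CCOC(=O)[C@@]1(O)[C@H](C)CC[C@H]2C(C)(C)CCC[C@]12C | intermediate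
9 | ethyl (4aS,8aS)-2,5,5,8a-tetramethyl-3,4,4a,5,6,7,8,8a-octahydronaphthalene-1-carboxylate [ethyl (5S,10S)-drim-8-en-11-oate] | CCOC(=O)C1=C(C)CC[C@H]2C(C)(C)CCC[C@]12C | intermediate
10 | [(4aS,8aS)-2,5,5,8a-tetramethyl-3,4,4a,5,6,7,8,8a-octahydronaphthalen-1-yl]methanol [(5S,10S)-drim-8-en-11-ol] | OCC1=C(C)CC[C@H]2C(C)(C)CCC[C@]12C | intermediate
11 | (4aS,8aS)-5-(bromomethyl)-1,1,4a,6-tetramethyl-1,2,3,4,4a,7,8,8a-octahydronaphthalene [(5S,10S)-11-bromodrim-8-ene] | BrCC1=C(C)CC[C@H]2C(C)(C)CCC[C@]12C | intermediate
12 | 1,2-bis[(4aS,8aS)-2,5,5,8a-tetramethyl-3,4,4a,5,6,7,8,8a-octahydronaphthalen-1-yl]ethane (CNP0372467.1) | CC1=C(CCC2=C(C)CC[C@H]3C(C)(C)CCC[C@]23C)[C@@]2(C)CCCC(C)(C)[C@@H]2CC1 | target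

**Step count.** Total: 8 steps. Longest linear sequence: 7 steps (1, 3, 4, 5, 6, 7, 8).

**Steps most likely to fail**

Step 3 (Proposed new method). The first ene event may take the 1,2-course at the keto carbonyl of 5 or stall at a spiro dihydropyran. The copper complex may be too weak a Lewis acid for the intermolecular event. The C5 cation of the ring closure may suffer methyl migration from C4. Facial selectivity at C9, or its relay to C10 through the chair, may be low or opposite in sense. The fallback sets out from 2 and 5 and comes back at 7, and runs the two ene events apart with known chemistry. Me2AlCl (1 equiv, CH2Cl2, −78 °C) should promote only the conjugate ene reaction and give keto ester 6, which is now isolated. Compound 6 is then closed by the known enantioselective intramolecular carbonyl-ene reaction of olefinic α-keto esters under [Cu((R,R)-tBu-box)(H2O)2](SbF6)2 (divalent copper). No compound outside the list is made (F0). If only the sense of induction is wrong, the ligand antipode serves, because C9 is erased in step 5.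

Step 8. The allyl radical or allyltitanium species may couple through C8 (head to tail), may be reduced to the hydrocarbon, or the labile bromide may eliminate to a diene before it couples. The fallback sets out from 11 and comes back at 12 by sulfone alkylation and desulfonylation. Bromide 11 with PhSO2Na in DMF at 25 °C should give drim-8-en-11-yl phenyl sulfone F1. Its anion (n-BuLi, THF, −78 °C) is alkylated with a second molecule of 11 to give 11-(phenylsulfonyl)-11,11′-bi(drim-8-ene) F2, as a mixture of epimers at the sulfone carbon. Reductive desulfonylation with LiBHEt3 and PdCl2(dppp) (divalent palladium, 5 mol %) in THF at 0 °C should deliver hydride to the less hindered allyl terminus and give 12 with the C8=C9 alkene in place.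

Step 4. Hydrogen uptake at the trisubstituted C5=C6 bond, flanked by the C4 gem-dimethyl group and the quaternary C10, may be slow or absent. The iridium may be tied up by the hydroxy ester, and facial selectivity may be lost if the directing effect fails. The fallback sets out from 7 and comes back at 8 by a change of mechanism: hydrogen-atom-transfer hydrogenation with Mn(dpm)3 (trivalent manganese, 10 mol %), PhSiH3 and tert-butyl hydroperoxide in isopropanol at 25 °C. This passes through the tertiary C5 radical and should give the thermodynamically preferred trans ring fusion. No compound outside the list is made (F0).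

Further compounds
F0 | step 3 | none | none
F1 | step 8 | drim-8-en-11-yl phenyl sulfone, {[(4aS,8aS)-2,5,5,8a-tetramethyl-3,4,4a,5,6,7,8,8a-octahydronaphthalen-1-yl]methanesulfonyl}benzene | O=S(=O)(CC1=C(C)CC[C@H]2C(C)(C)CCC[C@]12C)c1ccccc1
F2 | step 8 | 11-(phenylsulfonyl)-11,11′-bi(drim-8-ene) (epimers at the sulfone carbon) | O=S(=O)(C(CC1=C(C)CC[C@H]2C(C)(C)CCC[C@]12C)C1=C(C)CC[C@H]2C(C)(C)CCC[C@]12C)c1ccccc1
F0 | step 4 | none | none
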